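Ring B (the cyclohexenone; spiro[4.5]decane numbering) is disconnected across C5–C10 and C6–C7 into a ring A allenyl ketone and a 2-silyloxypenta-1,3-diene. One Diels–Alder reaction closes ring B by bonding the spiro carbon C5 to the methyl-bearing C10, creating the quaternary centre and the C10 stereocentre together and joining two halves of similar size. It exploits that C5 lies α to the oxygenated C1 (used as a ketone, making C5=C6 a dienophile) while the C8 carbonyl marks a 2-oxydiene. The precursor, (4S)-2-ethenylidene-4-isopropenylcyclopentanone, is made from (S)-limonene by cleaving its ring and reclosing it to a cyclopentene; its allene CH2 later becomes the C6 methyl.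

Key step: step 8

Remark: numbering used below is ring A = C1 (acyloxy carbon), C2, C3 (isopropenyl carbon), C4; C5 = spiro carbon; ring B = C6 (vinylic methyl carbon), C7, C8 (C=O), C9 (acetoxy carbon), C10 (CH–CH3); the trans C9-acetoxy/C10-methyl arrangement of the target is assumed to be the more stable one at the epimerisable C9.

Step 1
Reactants: 1 (S)-(−)-limonene, (4S)-1-methyl-4-(prop-1-en-2-yl)cyclohex-1-ene
Product: 2 (3S)-6-oxo-3-(prop-1-en-2-yl)heptanal
Conditions: O3 (1.0 equiv), CH2Cl2/MeOH, −78 °C; then Me2S, −78 °C to rt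
Reagents that add atoms: ozone [O-][O+]=O
Why: Chemoselective ozonolysis with reductive work-up, in which electrophilic ozone should cleave the more electron-rich trisubstituted ring alkene ahead of the 1,1-disubstituted isopropenyl group when one equivalent is delivered at low temperature; the stereocentre is not touched.

Step 2
Reactants: 2 (3S)-6-oxo-3-(prop-1-en-2-yl)heptanal
Product: 3 1-[(4R)-4-(prop-1-en-2-yl)cyclopent-1-en-1-yl]ethan-1-one
Conditions: KOH, H2O/MeOH, 0 °C to rt
Reagents that add atoms: none
Why: Intramolecular aldol condensation in which the ketone enolate at the internal CH2 attacks the more electrophilic aldehyde (5-enolexo closure) and dehydration gives the conjugated acetylcyclopentene; the stereocentre is not α to either carbonyl and cannot epimerise.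

Step 3
Reactants: 3 1-[(4R)-4-(prop-1-en-2-yl)cyclopent-1-en-1-yl]ethan-1-one
Product: 4 1-[(3R)-3-(prop-1-en-2-yl)-6-oxabicyclo[3.1.0]hexan-1-yl]ethan-1-one (both epoxide faces)
Conditions: H2O2 (30 % aq.), NaOH, MeOH, 0 °C
Reagents that add atoms: hydrogen peroxide OO
Why: Weitz–Scheffer nucleophilic epoxidation attacks only the electron-poor enone alkene and leaves the isopropenyl group; the facial outcome is immaterial because both new centres are erased again at compound 8.

Step 4
Reactants: 4 1-[(3R)-3-(prop-1-en-2-yl)-6-oxabicyclo[3.1.0]hexan-1-yl]ethan-1-one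
Product: 6 (3R)-1-ethynyl-3-(prop-1-en-2-yl)-6-oxabicyclo[3.1.0]hexane, via enol phosphate 5 (not isolated)
Conditions: LiN(iPr)2 (1.05 equiv), THF, −78 °C; ClP(O)(OEt)2; then LiN(iPr)2 (2.3 equiv), −78 °C to rt; H2O
Reagents that add atoms: none
Why: Negishi one-flask conversion of a methyl ketone into a terminal alkyne, in which the only available enolate (the other α-carbon is the fully substituted epoxide carbon) is O-phosphorylated and the enol phosphate is eliminated by amide base to the lithium acetylide.

Step 5
Reactants: 6 (3R)-1-ethynyl-3-(prop-1-en-2-yl)-6-oxabicyclo[3.1.0]hexane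
Product: 7 (4S)-2-ethenylidene-4-(prop-1-en-2-yl)cyclopentan-1-ol (C1 epimers)
Conditions: iBu2AlH (2 equiv), CH2Cl2, −78 to 0 °C; then H2O
Reagents that add atoms: none
Why: SN2′ hydride opening of an alkynyl oxirane (a known route to α-allenols), in which aluminium binds the epoxide oxygen and delivers hydride to the alkyne terminus so that the tertiary propargylic C–O bond breaks and the C5=C6=CH2 allene forms; the CH2 terminus means no axial chirality arises.

Step 6
Reactants: 7 (4S)-2-ethenylidene-4-(prop-1-en-2-yl)cyclopentan-1-ol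
Product: 8 (4S)-2-ethenylidene-4-(prop-1-en-2-yl)cyclopentan-1-one
Conditions: Dess–Martin periodinane, NaHCO3, CH2Cl2, 0 °C; used at once
Reagents that add atoms: none
Why: Dess–Martin oxidation of the secondary α-allenic alcohol under buffered, base-free conditions should give the conjugated allenyl ketone without isomerisation to the 2-vinylcyclopentenone.

Step 7
Reactants: 9 (3E)-pent-3-en-2-one
Product: 10 tert-butyl(dimethyl){[(3E)-penta-1,3-dien-2-yl]oxy}silane
Conditions: TBSOTf, Et3N, CH2Cl2, 0 °C
Reagents that add atoms: tert-butyldimethylsilyl trifluoromethanesulfonate CC(C)(C)[Si](C)(C)OS(=O)(=O)C(F)(F)F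
Why: Soft enolisation of the enone removes an α′-methyl proton and gives the cross-conjugated 2-silyloxydiene with the E-propenyl geometry retained.

Step 8
Reactants: 8 (4S)-2-ethenylidene-4-(prop-1-en-2-yl)cyclopentan-1-one; 10 tert-butyl(dimethyl){[(3E)-penta-1,3-dien-2-yl]oxy}silane
Product: 11 (3S,5R,10R)-8-{[tert-butyl(dimethyl)silyl]oxy}-10-methyl-6-methylidene-3-(prop-1-en-2-yl)spiro[4.5]dec-8-en-1-one
Conditions: Me2AlCl (0.2 equiv), CH2Cl2, −78 to −30 °C
Reagents that add atoms: none
Why: Concerted, asynchronous [4+2] cycloaddition between electron-rich diene 10 and the ketone-conjugated C5=C6 bond of allenone 8 activated by Me2AlCl; the closest precedent is the Diels–Alder reaction of α-substituted allenic ketones and esters with 2-silyloxydienes, which adds across the α,β bond and leaves an exocyclic methylene. Ring B closes in a six-membered pericyclic mode by forming C5–C10 and C6–C7 together, so the quaternary spiro centre is made at the bond that unites the two halves. Regiochemistry follows the frontier orbitals: the diene CH2 terminus next to the silyloxy carbon pairs with the central allene carbon C6 (β to C=O), and the methyl-bearing terminus with the α-carbon C5. The C10 methyl configuration comes from the E-diene geometry combined with endo approach of the Lewis-acid-bound C1 carbonyl, which places the methyl cis to C1 on ring B. The C5 configuration is set by approach of the diene to the face of ring A opposite the C3 isopropenyl group. The step needs chemoselectivity for the conjugated allene bond over the terminal one, secured by conjugation, and facial selectivity from a remote centre, secured only by the ring A envelope, so minor isomers are to be removed by chromatography.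

Step 9
Reactants: 11 (3S,5R,10R)-8-{[tert-butyl(dimethyl)silyl]oxy}-10-methyl-6-methylidene-3-(prop-1-en-2-yl)spiro[4.5]dec-8-en-1-one
Product: 13 (1R,3S,5R,10R)-8-{[tert-butyl(dimethyl)silyl]oxy}-10-methyl-6-methylidene-3-(prop-1-en-2-yl)spiro[4.5]dec-8-en-1-yl 2-methylpropanoate, via lithium alkoxide 12 (not isolated)
Conditions: LiBH(sBu)3 (1.1 equiv), THF, −78 °C; then iPrCOCl, DMAP, −78 °C to rt
Reagents that add atoms: 2-methylpropanoyl chloride CC(C)C(=O)Cl
Why: Ketone reduction by a bulky hydride followed by O-acylation of the alkoxide in the same flask, in which hydride should reach C1 from the face of the flat C6 methylidene and away from C10 and its methyl to give the 1R alkoxide (oxygen cis to C10), while the silyl enol ether masks C8.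

Step 10
Reactants: 13 (1R,3S,5R,10R)-8-{[tert-butyl(dimethyl)silyl]oxy}-10-methyl-6-methylidene-3-(prop-1-en-2-yl)spiro[4.5]dec-8-en-1-yl 2-methylpropanoate
Product: 15 (1R,3S,5R,9R,10S)-9-hydroxy-10-methyl-6-methylidene-8-oxo-3-(prop-1-en-2-yl)spiro[4.5]decan-1-yl 2-methylpropanoate, via silyloxy ketone 14 (not isolated)
Conditions: mCPBA (1.0 equiv), NaHCO3, CH2Cl2, −40 to 0 °C; then HF·pyridine, THF, 0 °C
Reagents that add atoms: 3-chloroperoxybenzoic acid OOC(=O)c1cccc(Cl)c1
Why: Rubottom oxidation, in which the peracid should epoxidise the electron-rich silyl enol ether far faster than the two 1,1-disubstituted alkenes and from the face opposite the C10 methyl and the C1 ester, so that after 1,4-silyl shift and fluoride cleavage the C9 hydroxyl is trans to the C10 methyl (9R).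

Step 11
Reactants: 15 (1R,3S,5R,9R,10S)-9-hydroxy-10-methyl-6-methylidene-8-oxo-3-(prop-1-en-2-yl)spiro[4.5]decan-1-yl 2-methylpropanoate
Product: 17 (1R,3S,5R,9R,10S)-9-acetoxy-6,10-dimethyl-8-oxo-3-(prop-1-en-2-yl)spiro[4.5]dec-6-en-1-yl 2-methylpropanoate, via methylidene acetate 16 (not isolated)
Conditions: Ac2O, Et3N, DMAP (cat.), CH2Cl2, 0 °C to rt; then DBU (0.2 equiv), rt
Reagents that add atoms: acetic anhydride CC(=O)OC(C)=O
Why: DMAP-catalysed acetylation followed by base-mediated β,γ- to α,β-enone isomerisation through the C7 dienolate, which protonates at the exocyclic CH2 to create the C6 methyl and the conjugated C6=C7 bond, the trans C9-acetate/C10-methyl arrangement being expected to persist under these equilibrating conditions.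

Compound list
1 | (S)-(−)-limonene, (4S)-1-methyl-4-(prop-1-en-2-yl)cyclohex-1-ene | C=C(C)[C@@H]1CC=C(C)CC1 | starting material
2 | (3S)-6-oxo-3-(prop-1-en-2-yl)heptanal | C=C(C)[C@H](CC=O)CCC(C)=O | intermediate
3 | 1-[(4R)-4-(prop-1-en-2-yl)cyclopent-1-en-1-yl]ethan-1-one | C=C(C)[C@@H]1CC=C(C1)C(C)=O | intermediate
4 | 1-[(3R)-3-(prop-1-en-2-yl)-6-oxabicyclo[3.1.0]hexan-1-yl]ethan-1-one (epoxide diastereomers) | C=C(C)[C@@H]1CC2OC2(C1)C(C)=O | intermediate
5 | diethyl 1-[(3R)-3-(prop-1-en-2-yl)-6-oxabicyclo[3.1.0]hexan-1-yl]ethenyl phosphate | C=C(C)[C@@H]1CC2OC2(C1)C(=C)OP(=O)(OCC)OCC | intermediate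
6 | (3R)-1-ethynyl-3-(prop-1-en-2-yl)-6-oxabicyclo[3.1.0]hexane (epoxide diastereomers) | C=C(C)[C@@H]1CC2OC2(C#C)C1 | intermediate
7 | (4S)-2-ethenylidene-4-(prop-1-en-2-yl)cyclopentan-1-ol (C1 epimers) | C=C(C)[C@@H]1CC(O)C(=C=C)C1 | intermediate
8 | (4S)-2-ethenylidene-4-(prop-1-en-2-yl)cyclopentan-1-one | C=C(C)[C@@H]1CC(=O)C(=C=C)C1 | intermediate
9 | (3E)-pent-3-en-2-one | C/C=C/C(C)=O | starting material
10 | tert-butyl(dimethyl){[(3E)-penta-1,3-dien-2-yl]oxy}silane | C=C(O[Si](C)(C)C(C)(C)C)/C=C/C | intermediate
11 | (3S,5R,10R)-8-{[tert-butyl(dimethyl)silyl]oxy}-10-methyl-6-methylidene-3-(prop-1-en-2-yl)spiro[4.5]dec-8-en-1-one | C=C(C)[C@@H]1CC(=O)[C@@]2(C1)C(=C)CC(O[Si](C)(C)C(C)(C)C)=C[C@H]2C | intermediate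
12 | lithium (1R,3S,5R,10R)-8-{[tert-butyl(dimethyl)silyl]oxy}-10-methyl-6-methylidene-3-(prop-1-en-2-yl)spiro[4.5]dec-8-en-1-olate | [Li+].C=C(C)[C@@H]1C[C@@H]([O-])[C@@]2(C1)C(=C)CC(O[Si](C)(C)C(C)(C)C)=C[C@H]2C | intermediate
13 | (1R,3S,5R,10R)-8-{[tert-butyl(dimethyl)silyl]oxy}-10-methyl-6-methylidene-3-(prop-1-en-2-yl)spiro[4.5]dec-8-en-1-yl 2-methylpropanoate | C=C(C)[C@@H]1C[C@@H](OC(=O)C(C)C)[C@@]2(C1)C(=C)CC(O[Si](C)(C)C(C)(C)C)=C[C@H]2C | intermediate
14 | (1R,3S,5R,9R,10S)-9-{[tert-butyl(dimethyl)silyl]oxy}-10-methyl-6-methylidene-8-oxo-3-(prop-1-en-2-yl)spiro[4.5]decan-1-yl 2-methylpropanoate | C=C(C)[C@@H]1C[C@@H](OC(=O)C(C)C)[C@@]2(C1)C(=C)CC(=O)[C@H](O[Si](C)(C)C(C)(C)C)[C@H]2C | intermediate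
15 | (1R,3S,5R,9R,10S)-9-hydroxy-10-methyl-6-methylidene-8-oxo-3-(prop-1-en-2-yl)spiro[4.5]decan-1-yl 2-methylpropanoate | C=C(C)[C@@H]1C[C@@H](OC(=O)C(C)C)[C@@]2(C1)C(=C)CC(=O)[C@H](O)[C@H]2C | intermediate
16 | (1R,3S,5R,9R,10S)-9-acetoxy-10-methyl-6-methylidene-8-oxo-3-(prop-1-en-2-yl)spiro[4.5]decan-1-yl 2-methylpropanoate | C=C(C)[C@@H]1C[C@@H](OC(=O)C(C)C)[C@@]2(C1)C(=C)CC(=O)[C@H](OC(C)=O)[C@H]2C | intermediate
17 | (1R,3S,5R,9R,10S)-9-acetoxy-6,10-dimethyl-8-oxo-3-(prop-1-en-2-yl)spiro[4.5]dec-6-en-1-yl 2-methylpropanoate | C=C(C)[C@@H]1C[C@@H](OC(=O)C(C)C)[C@@]2(C1)C(C)=CC(=O)[C@H](OC(C)=O)[C@H]2C | target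

Total step count: 11. Longest linear sequence: 10 (steps 1 to 6 and 8 to 11; step 7 is the one-step side branch to the diene).

Steps most likely to fail

1. Step 8 (Diels–Alder). The remote C3 centre may discriminate the two faces of ring A only weakly, the exo approach may compete, and the Lewis acid may divert the allenone into oligomerisation or an open-chain Mukaiyama–Michael adduct. The fallback is a stepwise anionic double Michael sequence that sets out from compound 9 (with compound 8) and returns at compound 11. Enone 9 is deprotonated with LiN(iPr)2 in THF at −78 °C to the cross-conjugated lithium (3E)-penta-1,3-dien-2-olate F2. Its CH2 terminus adds to the central allene carbon of 8 to give the ring A lithium enolate of the open-chain adduct F3. On warming, C5 of F3 closes ring B by 6-endo Michael addition onto the pendant enone, again forming C5–C10, within a lithium-bridged and reversible arrangement; this gives the spirocyclic lithium enolate F4. Silylation of F4 with TBSCl in THF/HMPA delivers 11.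

2. Step 5 (SN2′ reduction). Hydride may be delivered to the wrong epoxide carbon, or the terminal alkyne may be metalated or hydroaluminated, instead of the SN2′ opening. The fallback sets out from compound 6 and returns at compound 8, replacing steps 5 and 6 by a redox-neutral rearrangement. A mild Lewis acid (InCl3, CH2Cl2) should ionise the tertiary propargylic C–O bond and trigger a Meinwald 1,2-hydride shift from C1 to give the 2-ethynyl ketone (4S)-2-ethynyl-4-(prop-1-en-2-yl)cyclopentan-1-one F1. Brief exposure of F1 to Et3N then effects the propargyl-to-allenyl tautomerisation to 8.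

3. Step 9 (reduction of the C1 ketone). Hydride may approach from the C10 face, giving the C1 epimer. The fallback sets out from compound 11 and returns at compound 13. The reduction is worked up without acylation and the 1S alcohol (1S,3S,5R,10R)-8-{[tert-butyl(dimethyl)silyl]oxy}-10-methyl-6-methylidene-3-(prop-1-en-2-yl)spiro[4.5]dec-8-en-1-ol F5 is isolated. Mitsunobu esterification of F5 with 2-methylpropanoic acid (PPh3, DIAD, toluene) then installs the isobutyrate with inversion at C1 to give 13.

Further compounds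
F1 | step 5 | (4S)-2-ethynyl-4-(prop-1-en-2-yl)cyclopentan-1-one (C2 epimers) | C=C(C)[C@@H]1CC(=O)C(C#C)C1
F2 | step 8 | lithium (3E)-penta-1,3-dien-2-olate | [Li+].C=C([O-])/C=C/C
F3 | step 8 | lithium (4S)-2-[(5E)-4-oxohepta-1,5-dien-2-yl]-4-(prop-1-en-2-yl)cyclopent-1-en-1-olate | [Li+].C=C(C)[C@@H]1CC([O-])=C(C1)C(=C)CC(=O)/C=C/C
F4 | step 8 | lithium (3S,5R,10R)-10-methyl-6-methylidene-1-oxo-3-(prop-1-en-2-yl)spiro[4.5]dec-8-en-8-olate | [Li+].C=C(C)[C@@H]1CC(=O)[C@@]2(C1)C(=C)CC([O-])=C[C@H]2C
F5 | step 9 | (1S,3S,5R,10R)-8-{[tert-butyl(dimethyl)silyl]oxy}-10-methyl-6-methylidene-3-(prop-1-en-2-yl)spiro[4.5]dec-8-en-1-ol | C=C(C)[C@@H]1C[C@H](O)[C@@]2(C1)C(=C)CC(O[Si](C)(C)C(C)(C)C)=C[C@H]2C
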